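Don't stretch the first minutes of a run. Alder lost 8.70 % of its starting material by 4.00 min, so a straight line promises 32.6 % by 15.0 min, but it lost 22.0 %.

| flask | starting material | coupling partner | remark | time |
|---|---|---|---|---|
| alder | 0.25 M | 1 M | run made earlier |  |
| larch | 1 M | 1 M | run made earlier |  |
| ash | 0.50 M | 2 M | run made earlier |  |
| Friday's | 0.50 M | 1.00 M |  | 15 min |
| Saturday's | 0.50 M | 1.00 M |  | 30 min |

| run | time / min | mono adduct / % | starting material / % |
|---|---|---|---|
| alder | 2.00 | 5.9 | 94.0 |
| alder | 4.00 | 8.2 | 91.3 |
| alder | 6.00 | 11.8 | 88.1 |
| alder | 8.00 | 12.3 | 83.3 |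
| alder | 10.0 | 16.9 | 82.4 |
| alder | 12.0 | 16.2 | 78.1 |
| alder | 15.0 | 18.5 | 78.0 |
| larch | 1.33 | 3.5 | 95.2 |
| larch | 2.00 | 5.9 | 93.7 |
| larch | 3.00 | 7.5 | 94.5 |
| larch | 4.00 | 9.3 | 89.2 |
| larch | 6.00 | 11.6 | 87.1 |
| larch | 10.0 | 14.7 | 82.4 |
| larch | 15.0 | 18.1 | 80.1 |
| ash | 1.33 | 6.8 | 91.3 |
| ash | 4.00 | 15.5 | 84.6 |
| ash | 8.00 | 20.3 | 77.1 |
| ash | 10.0 | 21.3 | 74.1 |
| ash | 15.0 | 24.2 | 68.6 |

(standard deviation of a reading: 1 percentage point)



1. which of the two there is more of at the end, Friday's (bis adduct / mono adduct)
2. which of the two there is more of at the end, Saturday's (bis adduct / mono adduct)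
3. how much mono adduct is there at the end, in percent of the starting material charged: Friday's
4. how much mono adduct is there at the end, in percent of the starting material charged: Saturday's

Decide whether Saturday's flask should get its 30 min, or stop at Friday's 15 min.

Count turnovers: take the natural logarithm of charged over remaining starting material. Ash stands at 0.377 after 15.0 min, and this turnover count is what to carry. Alder and larch give 0.248 and 0.222 at 15.0 min, close despite 4.00 times the starting material in larch, so the count behaves as first order in starting material.

The count still slows in alder, where the starting material lost accounts for 0.0550 M of the 1 M coupling partner. My reckoning: coupling partner is also lost another way, second order in itself, and the count then follows the dose, charge of coupling partner times time. Ash at 8.00 min has dose 960 M·s and count 0.260, beside alder's 0.248 at dose 900 M·s.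

Saturday's dose 1800 M·s equals that of ash at 15.0 min, so I put Saturday's at count 0.377, and take from the ash readings mono adduct 24.2 % and, from the gap in their balance, bis adduct 7.20 %. Friday's dose matches alder and larch at 15.0 min, which read 18.3 % mono adduct on average. Leave Saturday's the full time, for 5.9 percentage points more mono adduct than my figure for Friday's.

The forecast gives 18.3 % for Friday's, and 21 % for Saturday's, below my figure, with mono adduct ahead on both days: “Mono stays dominant, though the extrapolation is less certain.”

The flask gives 19.1 % mono adduct against 2.70 % bis adduct on Friday's, and 23.9 % against 4.82 % on Saturday's.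

    starting material + coupling partner → mono adduct + by-product (k = 0.0340 /M/min)
    coupling partner + mono adduct → bis adduct + by-product (k = 0.0360 /M/min)
    2 coupling partner → self-condensation product (k = 0.0770 /M/min)

In Friday's flask, coupling partner goes 9.1 times faster to self-condensation product than to mono adduct at the start, and still 6.4 times faster at 3.11 min. Friday's flask holds 25.5 % of its coupling partner at 15.0 min, and Saturday's 13.1 % at 30.0 min. Saturday's count is 0.338, against the 0.377 carried. The neighbour flask, Friday's charge read at 4.0 min, has count 0.103, beside 0.0910 in alder and 0.114 in larch at the same dose, and holds 9.28 % mono adduct.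

The earlier runs and the new flask come from a simulation with made-up constants; scatter was added.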